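## Retrosynthetic overview

1. Target 23 ← 22 by hydroxyl-directed epoxidation of C4=C5 (oxirane formed last).
2. Ten-membered ring ← C6–C7 bond by electroreductive, chromium-catalysed intramolecular allylation of a Z-enal by a 3-(bromomethyl)butenolide (19 → 22); this also sets C6 and C7 from C8.
3. Butenolide ring (formed first) ← ring-closing metathesis of the 2-(bromomethyl)acrylate of the C8 vinyl carbinol (18 → 19).
4. C1=C10 olefin with the C14 oxygen ← three-component β-oxido ylide coupling of a nerol-derived aldehyde (4), phosphonium salt 9 and formaldehyde.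
5. C8 is bought in (S)-α-hydroxy-γ-butyrolactone (from L-malic acid); the C4=C5 geometry is bought in nerol; ring order: butenolide → ten-membered carbocycle → oxirane.

Convention: C1–C15 are germacrane atom labels (C12 lactone carbonyl, C13 exocyclic methylene, C14 acyloxymethyl carbon, C15 methyl on C4).

## Route

Step 1
Reactants: 1 nerol
Product: 2 tert-butyl{[(2Z)-3,7-dimethylocta-2,6-dien-1-yl]oxy}diphenylsilane
Conditions: TBDPSCl, imidazole, DMF, 0 °C to rt
Reagents that add atoms: tert-butyl(chloro)diphenylsilane, CC(C)(C)[Si](Cl)(c1ccccc1)c1ccccc1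
Why: O-silylation of the primary allylic alcohol gives an ether that survives organolithium reagents and periodic acid; no stereocentre is involved.

Step 2
Reactants: 2 tert-butyl{[(2Z)-3,7-dimethylocta-2,6-dien-1-yl]oxy}diphenylsilane
Product: 3 tert-butyl{[(2Z)-5-(3,3-dimethyloxiran-2-yl)-3-methylpent-2-en-1-yl]oxy}diphenylsilane (racemic at the oxirane carbon)
Conditions: mCPBA, CH2Cl2, 0 °C
Reagents that add atoms: 3-chloroperbenzoic acid, OOC(=O)c1cccc(Cl)c1
Why: Prilezhaev epoxidation picks the remote, more electron-rich trisubstituted olefin over the one deactivated by the allylic silyloxy group; the new centre is racemic and is deleted in step 3.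

Step 3
Reactants: 3 tert-butyl{[(2Z)-5-(3,3-dimethyloxiran-2-yl)-3-methylpent-2-en-1-yl]oxy}diphenylsilane
Product: 4 (4Z)-6-[(tert-butyldiphenylsilyl)oxy]-4-methylhex-4-enal
Conditions: H5IO6, THF/H2O, 0 °C
Reagents that add atoms: none
Why: acid-mediated epoxide hydrolysis followed by Malaprade glycol cleavage releases acetone and the C1 aldehyde while the Z olefin (future C4=C5) is untouched.

Step 4
Reactants: 5 (3S)-3-hydroxyoxolan-2-one
Product: 6 (3S)-oxolane-2,3-diol (anomer mixture)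
Conditions: i-Bu2AlH (2.2 equiv), CH2Cl2, −78 °C; aq. potassium sodium tartrate
Reagents that add atoms: none
Why: partial hydride reduction of the lactone stops at the lactol at −78 °C and does not touch the bought carbinol centre (future C8).

Step 5
Reactants: 6 (3S)-oxolane-2,3-diol
Product: 7 (3S)-pent-4-ene-1,3-diol
Conditions: Ph3PCH3Br, KOt-Bu, THF, 0 °C to 65 °C
Reagents that add atoms: methyltriphenylphosphonium bromide, C[P+](c1ccccc1)(c1ccccc1)c1ccccc1.[Br-]
Why: Wittig methylenation of the ring-opened hydroxy aldehyde installs the C7 vinyl group, and the adjacent alkoxide suppresses enolisation so the stereocentre is kept.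

Step 6
Reactants: 7 (3S)-pent-4-ene-1,3-diol
Product: 8 (3S)-5-iodopent-1-en-3-ol
Conditions: I2, PPh3, imidazole, CH2Cl2, 0 °C
Reagents that add atoms: iodine, II
Why: Appel-type (Garegg–Samuelsson) iodination is selective for the unhindered primary alcohol over the secondary allylic one.

Step 7
Reactants: 8 (3S)-5-iodopent-1-en-3-ol
Product: 9 [(3S)-3-hydroxypent-4-en-1-yl]triphenylphosphonium iodide
Conditions: PPh3, MeCN, 80 °C
Reagents that add atoms: triphenylphosphine, c1ccc(cc1)P(c1ccccc1)c1ccccc1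
Why: SN2 quaternisation of the primary iodide gives the salt whose α-carbon becomes C10.

Step 8
Reactants: 9 [(3S)-3-hydroxypent-4-en-1-yl]triphenylphosphonium iodide; 4 (4Z)-6-[(tert-butyldiphenylsilyl)oxy]-4-methylhex-4-enal
Product: 12 (3S,5Z,9Z)-11-[(tert-butyldiphenylsilyl)oxy]-5-(hydroxymethyl)-9-methylundeca-1,5,9-trien-3-ol, via lithium alkoxide ylide 10 (not isolated), via beta-oxido ylide 11 (not isolated)
Conditions: n-BuLi (2 equiv), THF, −78 to 0 °C; 4, −78 °C; PhLi (1.1 equiv), −78 to −30 °C; (CH2O)n, 0 °C to rt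
Reagents that add atoms: formaldehyde (from paraformaldehyde), C=O
Why: Corey–Schlosser β-oxido ylide olefination, in which the lithium betaine from 10 and 4 is deprotonated to 11, hydroxymethylated and collapses so that the CH2OH (C14) ends cis to the aldehyde-derived chain (C2) and the ylide substituent (C9) trans, as in the target.

Step 9
Reactants: 12 (3S,5Z,9Z)-11-[(tert-butyldiphenylsilyl)oxy]-5-(hydroxymethyl)-9-methylundeca-1,5,9-trien-3-ol; 13 (2E)-2-methylbut-2-enoyl chloride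
Product: 14 (2Z,6Z)-8-[(tert-butyldiphenylsilyl)oxy]-2-[(2S)-2-hydroxybut-3-en-1-yl]-6-methylocta-2,6-dien-1-yl (2E)-2-methylbut-2-enoate
Conditions: 2,4,6-collidine, CH2Cl2, −40 °C
Reagents that add atoms: none
Why: acylation with the hindered, conjugated acid chloride at low temperature takes the primary allylic alcohol (C14) and leaves the secondary allylic alcohol (C8) free.

Step 10
Reactants: 14 (2Z,6Z)-8-[(tert-butyldiphenylsilyl)oxy]-2-[(2S)-2-hydroxybut-3-en-1-yl]-6-methylocta-2,6-dien-1-yl (2E)-2-methylbut-2-enoate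
Product: 15 (2Z,6Z)-8-hydroxy-2-[(2S)-2-hydroxybut-3-en-1-yl]-6-methylocta-2,6-dien-1-yl (2E)-2-methylbut-2-enoate
Conditions: Bu4NF, AcOH, THF, 0 °C to rt
Reagents that add atoms: none
Why: buffered fluoride desilylation frees the C6 alcohol without cleaving or migrating the tiglate.

Step 11
Reactants: 15 (2Z,6Z)-8-hydroxy-2-[(2S)-2-hydroxybut-3-en-1-yl]-6-methylocta-2,6-dien-1-yl (2E)-2-methylbut-2-enoate
Product: 16 (2Z,6Z)-2-[(2S)-2-hydroxybut-3-en-1-yl]-6-methyl-8-oxoocta-2,6-dien-1-yl (2E)-2-methylbut-2-enoate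
Conditions: TEMPO (10 mol %), PhI(OAc)2, CH2Cl2, rt
Reagents that add atoms: none
Why: oxoammonium (TEMPO) oxidation converts the primary allylic alcohol to the Z-enal without olefin isomerisation and is far slower on the secondary C8 carbinol.

Step 12
Reactants: 16 (2Z,6Z)-2-[(2S)-2-hydroxybut-3-en-1-yl]-6-methyl-8-oxoocta-2,6-dien-1-yl (2E)-2-methylbut-2-enoate; 17 2-(bromomethyl)prop-2-enoic acid
Product: 18 (2Z,6Z)-2-[(2S)-2-{[2-(bromomethyl)prop-2-enoyl]oxy}but-3-en-1-yl]-6-methyl-8-oxoocta-2,6-dien-1-yl (2E)-2-methylbut-2-enoate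
Conditions: DCC, DMAP (5 mol %), CH2Cl2, −20 to 0 °C
Reagents that add atoms: none
Why: Steglich esterification acylates the C8 alcohol with retention, putting C11, C12 and C13 in place.

Step 13
Reactants: 18 (2Z,6Z)-2-[(2S)-2-{[2-(bromomethyl)prop-2-enoyl]oxy}but-3-en-1-yl]-6-methyl-8-oxoocta-2,6-dien-1-yl (2E)-2-methylbut-2-enoate
Product: 19 (2Z,6Z)-2-{[(2S)-4-(bromomethyl)-5-oxo-2,5-dihydrofuran-2-yl]methyl}-6-methyl-8-oxoocta-2,6-dien-1-yl (2E)-2-methylbut-2-enoate
Conditions: second-generation Hoveyda–Grubbs catalyst (5 mol %), toluene (5 mM), 60 °C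
Reagents that add atoms: none
Why: ring-closing metathesis between the terminal vinyl group and the acrylate closes the five-membered butenolide with loss of ethene, while the trisubstituted olefins and the enal are inert.

Step 14
Reactants: 19 (2Z,6Z)-2-{[(2S)-4-(bromomethyl)-5-oxo-2,5-dihydrofuran-2-yl]methyl}-6-methyl-8-oxoocta-2,6-dien-1-yl (2E)-2-methylbut-2-enoate
Product: 22 [(3aS,4R,5Z,9Z,11aS)-4-hydroxy-6-methyl-3-methylidene-2-oxo-2,3,3a,4,7,8,11,11a-octahydrocyclodeca[b]furan-10-yl]methyl (2E)-2-methylbut-2-enoate, via allylchromium dichloride 20 (not isolated), via trimethylsilyl ether 21 (not isolated)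
Conditions: CrCl2 (20 mol %), Me3SiCl (3 equiv), Bu4NClO4 (0.1 M), THF/DMF 4:1, undivided cell, Al anode, graphite-felt cathode, constant current (about 2.2 F/mol), 19 added over 10 h to 2 mM, 25 °C; then aq. citric acid, THF
Reagents that add atoms: none
Why: Proposed new method: cathodically regenerated divalent chromium inserts into the allylic C–Br bond of 19 to give allylchromium 20, whose γ-carbon C7 adds to the tethered Z-enal through a Zimmerman–Traxler chair (attack anti to the C9 arm on the butenolide gives H7/H8 trans, and the ring-locked allyl geometry gives the 6,7-anti adduct, 6R in 22), while Me3SiCl releases the trivalent chromium alkoxide as silyl ether 21 so the catalyst turns over and translactonisation is blocked, and slow addition keeps ring closure ahead of dimerisation; the closest known reactions are stoichiometric CrCl2 Nozaki–Hiyama (Barbier-type) macrocyclisations of allylic halides onto aldehydes and intermolecular chromium-catalysed electroreductive allylations, neither shown for a bromomethylbutenolide or for ring closure under electrocatalysis.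

Step 15
Reactants: 22 [(3aS,4R,5Z,9Z,11aS)-4-hydroxy-6-methyl-3-methylidene-2-oxo-2,3,3a,4,7,8,11,11a-octahydrocyclodeca[b]furan-10-yl]methyl (2E)-2-methylbut-2-enoate
Product: 23 (4S,5R,6S,7S,8S)-4,5-epoxy-6-hydroxy-14-{[(2E)-2-methylbut-2-enoyl]oxy}germacra-1(10),11(13)-dien-12,8-olide (C2 trans to C9 across C1=C10; C3 cis to C6 on the oxirane)
Conditions: VO(acac)2 (5 mol %), t-BuOOH, CH2Cl2, 0 °C
Reagents that add atoms: tert-butyl hydroperoxide, CC(C)(C)OO
Why: vanadium-catalysed hydroxyl-directed (Sharpless–Michaelson) epoxidation delivers oxygen only to the allylic-alcohol olefin C4=C5, syn to the C6 hydroxyl in the conformer with H6 eclipsing the olefin (allylic 1,3-strain with C3), which gives the threo (4S,5R) oxirane and leaves C1=C10 and both enoates alone.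

## Compound list

1 | nerol, (2Z)-3,7-dimethylocta-2,6-dien-1-ol | CC(C)=CCC/C(C)=C\CO | starting material
2 | tert-butyl{[(2Z)-3,7-dimethylocta-2,6-dien-1-yl]oxy}diphenylsilane | CC(C)=CCC/C(C)=C\CO[Si](c1ccccc1)(c1ccccc1)C(C)(C)C | intermediate
3 | tert-butyl{[(2Z)-5-(3,3-dimethyloxiran-2-yl)-3-methylpent-2-en-1-yl]oxy}diphenylsilane (racemic oxirane centre) | CC1(C)OC1CC/C(C)=C\CO[Si](c1ccccc1)(c1ccccc1)C(C)(C)C | intermediate
4 | (4Z)-6-[(tert-butyldiphenylsilyl)oxy]-4-methylhex-4-enal | O=CCC/C(C)=C\CO[Si](c1ccccc1)(c1ccccc1)C(C)(C)C | intermediate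
5 | (3S)-3-hydroxyoxolan-2-one, (S)-α-hydroxy-γ-butyrolactone | O[C@H]1CCOC1=O | starting material
6 | (3S)-oxolane-2,3-diol (anomer mixture) | O[C@H]1CCOC1O | intermediate
7 | (3S)-pent-4-ene-1,3-diol | O[C@H](C=C)CCO | intermediate
8 | (3S)-5-iodopent-1-en-3-ol | O[C@H](C=C)CCI | intermediate
9 | [(3S)-3-hydroxypent-4-en-1-yl]triphenylphosphonium iodide | O[C@H](C=C)CC[P+](c1ccccc1)(c1ccccc1)c1ccccc1.[I-] | intermediate
10 | lithium (3S)-5-(triphenylphosphoranylidene)pent-1-en-3-olate (lithium alkoxide ylide, not isolated) | [Li]O[C@H](C=C)CC=P(c1ccccc1)(c1ccccc1)c1ccccc1 | intermediate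
11 | dilithium β-oxido ylide from 10 and 4 (oxido carbon unassigned, not isolated) | [Li]O[C@H](C=C)CC(=P(c1ccccc1)(c1ccccc1)c1ccccc1)C(O[Li])CC/C(C)=C\CO[Si](c1ccccc1)(c1ccccc1)C(C)(C)C | intermediate
12 | (3S,5Z,9Z)-11-[(tert-butyldiphenylsilyl)oxy]-5-(hydroxymethyl)-9-methylundeca-1,5,9-trien-3-ol | C=C[C@@H](O)C/C(CO)=C/CC/C(C)=C\CO[Si](c1ccccc1)(c1ccccc1)C(C)(C)C | intermediate
13 | (2E)-2-methylbut-2-enoyl chloride (tigloyl chloride) | C/C=C(\C)C(Cl)=O | starting material
14 | (2Z,6Z)-8-[(tert-butyldiphenylsilyl)oxy]-2-[(2S)-2-hydroxybut-3-en-1-yl]-6-methylocta-2,6-dien-1-yl (2E)-2-methylbut-2-enoate | C=C[C@@H](O)C/C(COC(=O)/C(C)=C/C)=C/CC/C(C)=C\CO[Si](c1ccccc1)(c1ccccc1)C(C)(C)C | intermediate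
15 | (2Z,6Z)-8-hydroxy-2-[(2S)-2-hydroxybut-3-en-1-yl]-6-methylocta-2,6-dien-1-yl (2E)-2-methylbut-2-enoate | C=C[C@@H](O)C/C(COC(=O)/C(C)=C/C)=C/CC/C(C)=C\CO | intermediate
16 | (2Z,6Z)-2-[(2S)-2-hydroxybut-3-en-1-yl]-6-methyl-8-oxoocta-2,6-dien-1-yl (2E)-2-methylbut-2-enoate | C=C[C@@H](O)C/C(COC(=O)/C(C)=C/C)=C/CC/C(C)=C\C=O | intermediate
17 | 2-(bromomethyl)prop-2-enoic acid | C=C(CBr)C(=O)O | starting material
18 | (2Z,6Z)-2-[(2S)-2-{[2-(bromomethyl)prop-2-enoyl]oxy}but-3-en-1-yl]-6-methyl-8-oxoocta-2,6-dien-1-yl (2E)-2-methylbut-2-enoate | C=C[C@@H](OC(=O)C(=C)CBr)C/C(COC(=O)/C(C)=C/C)=C/CC/C(C)=C\C=O | intermediate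
19 | (2Z,6Z)-2-{[(2S)-4-(bromomethyl)-5-oxo-2,5-dihydrofuran-2-yl]methyl}-6-methyl-8-oxoocta-2,6-dien-1-yl (2E)-2-methylbut-2-enoate | O=C1O[C@@H](C/C(COC(=O)/C(C)=C/C)=C/CC/C(C)=C\C=O)C=C1CBr | intermediate
20 | allylchromium dichloride derived from 19 (trivalent chromium on C13, not isolated) | Cl[Cr](Cl)CC1=C[C@H](C/C(COC(=O)/C(C)=C/C)=C/CC/C(C)=C\C=O)OC1=O | intermediate
21 | 6-O-trimethylsilyl ether of 22 (not isolated) | C=C1C(=O)O[C@H]2C/C(COC(=O)/C(C)=C/C)=C/CC/C(C)=C\[C@@H](O[Si](C)(C)C)[C@H]12 | intermediate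
22 | [(3aS,4R,5Z,9Z,11aS)-4-hydroxy-6-methyl-3-methylidene-2-oxo-2,3,3a,4,7,8,11,11a-octahydrocyclodeca[b]furan-10-yl]methyl (2E)-2-methylbut-2-enoate; germacrane labels (4Z,6R,7S,8S), C2 trans to C9 across C1=C10 | C=C1C(=O)O[C@H]2C/C(COC(=O)/C(C)=C/C)=C/CC/C(C)=C\[C@@H](O)[C@H]12 | intermediate
23 | (4S,5R,6S,7S,8S)-4,5-epoxy-6-hydroxy-14-{[(2E)-2-methylbut-2-enoyl]oxy}germacra-1(10),11(13)-dien-12,8-olide (CNP0116446.1) | C=C1C(=O)O[C@H]2C/C(COC(=O)/C(C)=C/C)=C/CC[C@]3(C)O[C@@H]3[C@@H](O)[C@H]12 | target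

## Step count and risk

Total steps: 15. Longest linear sequence: 12 steps (steps 4–15, from 5); the nerol branch (steps 1–3) joins at step 8.

Most likely to fail:

Step 8 (three-component β-oxido ylide coupling; moderate yields, sensitive to temperature and to the free alkoxide in the ylide). The fallback sets out from iodide 8 and aldehyde 4 and comes back at diol 12, using a Still–Gennari olefination in place of the ylide cascade. Iodide 8 is silylated (Et3SiCl, imidazole) to (3S)-5-iodo-3-[(triethylsilyl)oxy]pent-1-ene F1. Michaelis–Becker alkylation of HP(O)(OCH2CF3)2 with KN(SiMe3)2 gives bis(2,2,2-trifluoroethyl) {(3S)-3-[(triethylsilyl)oxy]pent-4-en-1-yl}phosphonate F2. C-Acylation (LiN(SiMe3)2, ClCO2Me, −78 °C) gives methyl (4S)-2-[bis(2,2,2-trifluoroethoxy)phosphoryl]-4-[(triethylsilyl)oxy]hex-5-enoate F3. Olefination of 4 (KN(SiMe3)2, 18-crown-6, THF, −78 °C) gives methyl (2Z,6Z)-8-[(tert-butyldiphenylsilyl)oxy]-6-methyl-2-{(2S)-2-[(triethylsilyl)oxy]but-3-en-1-yl}octa-2,6-dienoate F4, with the ester (future C14) cis to C2. Reduction with i-Bu2AlH gives (2Z,6Z)-8-[(tert-butyldiphenylsilyl)oxy]-6-methyl-2-{(2S)-2-[(triethylsilyl)oxy]but-3-en-1-yl}octa-2,6-dien-1-ol F5, and PPTS in MeOH removes only the triethylsilyl group to return 12.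

Step 14 (the proposed electroreductive chromium-catalysed macrocyclisation; risks are oligomerisation, direct cathodic reduction of the enal or bromide, and α- instead of γ-attack). The fallback sets out from 19 and comes back at 22 through known allylboron chemistry instead of an organochromium species. Pd2(dba)3 (2 mol %) and B2pin2 in toluene at 40 °C, with 19 added slowly, convert the allylic bromide (much faster in oxidative addition to zerovalent palladium than the allylic tiglate) into (2Z,6Z)-6-methyl-8-oxo-2-({(2S)-5-oxo-4-[(4,4,5,5-tetramethyl-1,3,2-dioxaborolan-2-yl)methyl]-2,5-dihydrofuran-2-yl}methyl)octa-2,6-dien-1-yl (2E)-2-methylbut-2-enoate F6. This 2-alkoxycarbonyl allylboronate closes the ring by thermal intramolecular allylboration through the same chair (Sc(OTf)3, 10 mol %, if sluggish), and aqueous work-up gives 22.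

Step 15 (facial selectivity of oxygen delivery inside the ten-membered ring is predicted from the acyclic model, not proven). The fallback sets out from 22 and comes back at 23 by a halohydrin detour that gives the complementary facial outcome to direct oxygen transfer. NBS in THF/H2O at 0 °C forms the bromonium ion on the exposed face of C4=C5 and water opens it at the tertiary carbon, giving (4S,5S,6S,7S,8S)-5-bromo-4,6-dihydroxy-14-{[(2E)-2-methylbut-2-enoyl]oxy}germacra-1(10),11(13)-dien-12,8-olide F7. Ag2O in CH2Cl2 then closes the oxirane with inversion at C5 to give 23.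

Further compounds
F1 | step 8 | (3S)-5-iodo-3-[(triethylsilyl)oxy]pent-1-ene | C=C[C@@H](O[Si](CC)(CC)CC)CCI
F2 | step 8 | bis(2,2,2-trifluoroethyl) {(3S)-3-[(triethylsilyl)oxy]pent-4-en-1-yl}phosphonate | C=C[C@@H](O[Si](CC)(CC)CC)CCP(=O)(OCC(F)(F)F)OCC(F)(F)F
F3 | step 8 | methyl (4S)-2-[bis(2,2,2-trifluoroethoxy)phosphoryl]-4-[(triethylsilyl)oxy]hex-5-enoate | C=C[C@@H](O[Si](CC)(CC)CC)CC(C(=O)OC)P(=O)(OCC(F)(F)F)OCC(F)(F)F
F4 | step 8 | methyl (2Z,6Z)-8-[(tert-butyldiphenylsilyl)oxy]-6-methyl-2-{(2S)-2-[(triethylsilyl)oxy]but-3-en-1-yl}octa-2,6-dienoate | C=C[C@@H](O[Si](CC)(CC)CC)C/C(C(=O)OC)=C/CC/C(C)=C\CO[Si](c1ccccc1)(c1ccccc1)C(C)(C)C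
F5 | step 8 | (2Z,6Z)-8-[(tert-butyldiphenylsilyl)oxy]-6-methyl-2-{(2S)-2-[(triethylsilyl)oxy]but-3-en-1-yl}octa-2,6-dien-1-ol | C=C[C@@H](O[Si](CC)(CC)CC)C/C(CO)=C/CC/C(C)=C\CO[Si](c1ccccc1)(c1ccccc1)C(C)(C)C
F6 | step 14 | (2Z,6Z)-6-methyl-8-oxo-2-({(2S)-5-oxo-4-[(4,4,5,5-tetramethyl-1,3,2-dioxaborolan-2-yl)methyl]-2,5-dihydrofuran-2-yl}methyl)octa-2,6-dien-1-yl (2E)-2-methylbut-2-enoate | CC1(C)OB(CC2=C[C@H](C/C(COC(=O)/C(C)=C/C)=C/CC/C(C)=C\C=O)OC2=O)OC1(C)C
F7 | step 15 | (4S,5S,6S,7S,8S)-5-bromo-4,6-dihydroxy-14-{[(2E)-2-methylbut-2-enoyl]oxy}germacra-1(10),11(13)-dien-12,8-olide | C=C1C(=O)O[C@H]2C/C(COC(=O)/C(C)=C/C)=C/CC[C@](C)(O)[C@@H](Br)[C@@H](O)[C@H]12
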